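The plan cuts the alkyl C–O bond of the α-methylene ε-lactone. The lactone oxygen on the quaternary carbon C12 and the acetoxy group on the neighbouring C11 are read as the two ends of a cis-11,12-epoxide. In the key step a malonic acid on C1 opens this epoxide at its tertiary carbon (7-exo, inversion), which closes the seven-membered ring O–C12–C13–C14–C1–C15–C16, sets C12 and frees the C11 hydroxyl. The precursor is a 14-membered carbocycle, already bridged by the C4–O–C7 tetrahydrofuran, that carries the (11S,12R)-epoxide, a silylated C8 carbinol and the C3 acetate; decarboxylative methylenation and acetylation then finish the target.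

Key step: step 15

Remark: cembrane numbering is used (ring C1–C14; C1 bears C15(=C17H2)–C16O2; methyls on C4, C8, C12), and (S)-(+)-linalool and nerol are taken as commercial.

Step 1
Reactants: 1 (S)-(+)-linalool
Product: 2 (2E,6S)-2,6-dimethylocta-2,7-diene-1,6-diol
Conditions: SeO2 (cat.), t-BuOOH, CH2Cl2, 0 °C → rt
Reagents that add atoms: tert-butyl hydroperoxide, CC(C)(C)OO (oxygen delivered through SeO2, O=[Se]=O)
Why: Allylic oxidation with SeO2 and t-BuOOH (ene reaction followed by [2,3]-sigmatropic shift) should hydroxylate the (E)-methyl group of the trisubstituted olefin selectively, because the ethenyl group has no allylic hydrogen and the existing stereocenter is not involved.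

Step 2
Reactants: 2 (2E,6S)-2,6-dimethylocta-2,7-diene-1,6-diol
Product: 4 (2S)-2-[(2R,5S)-5-ethenyl-5-methyloxolan-2-yl]propane-1,2-diol, via epoxy triol 3 (not isolated)
Conditions: Ti(Oi-Pr)4, L-(+)-diethyl tartrate, t-BuOOH, 4 Å MS, CH2Cl2, −20 °C; then CSA (cat.), rt
Reagents that add atoms: tert-butyl hydroperoxide, CC(C)(C)OO
Why: Sharpless asymmetric epoxidation of the primary (E)-allylic alcohol with L-(+)-diethyl tartrate should give the (2S,3S)-epoxide 3, which the tertiary hydroxyl then opens in a 5-exo attack with inversion at the epoxide carbon remote from the CH2OH group, so that the new ring stereocenter is R and the ethenyl and diol-bearing groups are cis on the tetrahydrofuran.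

Step 3
Reactants: 4 (2S)-2-[(2R,5S)-5-ethenyl-5-methyloxolan-2-yl]propane-1,2-diol
Product: 5 1-[(2R,5S)-5-ethenyl-5-methyloxolan-2-yl]ethan-1-one
Conditions: NaIO4, THF/H2O (pH 7), 0 °C
Reagents that add atoms: none
Why: Periodate glycol cleavage of the 1,2-diol removes the CH2OH carbon as formaldehyde and leaves the methyl ketone under neutral conditions that do not epimerize the α-alkoxy center.

Step 4
Reactants: 6 nerol
Product: 7 [(2S,3R)-3-methyl-3-(4-methylpent-3-en-1-yl)oxiran-2-yl]methanol
Conditions: Ti(Oi-Pr)4 (cat.), L-(+)-diethyl tartrate, t-BuOOH, 4 Å MS, CH2Cl2, −20 °C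
Reagents that add atoms: tert-butyl hydroperoxide, CC(C)(C)OO
Why: Sharpless asymmetric epoxidation of the (Z)-allylic alcohol with L-(+)-diethyl tartrate should give the (2S,3R) cis-epoxide by reagent control, the unfunctionalized isopropylidene olefin being untouched.

Step 5
Reactants: 7 [(2S,3R)-3-methyl-3-(4-methylpent-3-en-1-yl)oxiran-2-yl]methanol
Product: 8 [(2S,3R)-3-methyl-3-(4-methylpent-3-en-1-yl)oxiran-2-yl]methyl trifluoromethanesulfonate
Conditions: Tf2O, 2,6-lutidine, CH2Cl2, −78 °C (used at once)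
Reagents that add atoms: trifluoromethanesulfonic anhydride, O=S(=O)(OS(=O)(=O)C(F)(F)F)C(F)(F)F
Why: Triflation of the primary alcohol at low temperature gives a glycidyl-type triflate that reacts by direct SN2 displacement at the primary carbon and is used at once.

Step 6
Reactants: 5 1-[(2R,5S)-5-ethenyl-5-methyloxolan-2-yl]ethan-1-one; 8 epoxy triflate
Product: 10 1-[(2R,5S)-5-ethenyl-5-methyloxolan-2-yl]-3-[(2S,3R)-3-methyl-3-(4-methylpent-3-en-1-yl)oxiran-2-yl]propan-1-one, via lithium enolate 9 (not isolated)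
Conditions: LDA, THF, −78 °C; then 8, THF/DMPU, −78 → −40 °C
Reagents that add atoms: none
Why: Kinetic deprotonation at the methyl group and C-alkylation of the lithium enolate by the primary triflate (enolate alkylation) should form the C9–C10 bond with the ring and epoxide stereocenters untouched.

Step 7
Reactants: 10 epoxy ketone
Product: 12 triethyl{[(2S)-2-[(2R,5S)-5-ethenyl-5-methyloxolan-2-yl]-4-[(2S,3R)-3-methyl-3-(4-methylpent-3-en-1-yl)oxiran-2-yl]butan-2-yl]oxy}silane, via bromomagnesium alkoxide 11 (not isolated)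
Conditions: MeMgBr, THF, −78 °C; then TESOTf, 2,6-lutidine, −78 → 0 °C
Reagents that add atoms: methylmagnesium bromide, C[Mg]Br; triethylsilyl trifluoromethanesulfonate, CC[Si](CC)(CC)OS(=O)(=O)C(F)(F)F
Why: Chelation-controlled Grignard addition (Cram-chelate model, magnesium bridging the ring oxygen and the carbonyl oxygen) should bring the methyl group in from the face anti to the ring CH2 and set the tertiary carbinol as S, and silylation of the alkoxide in the same flask stops it from attacking the nearby epoxide in a 5-exo manner.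

Step 8
Reactants: 12 silyl ether diene
Product: 13 (2S,5R)-2-methyl-5-[(2S)-4-[(2S,3R)-3-methyl-3-(3-oxopropyl)oxiran-2-yl]-2-(triethylsilyloxy)butan-2-yl]oxolane-2-carbaldehyde
Conditions: O3, CH2Cl2/MeOH, pyridine, −78 °C; then Me2S
Reagents that add atoms: ozone, [O-][O+]=O
Why: Ozonolysis with reductive work-up cleaves the ethenyl and isopropylidene groups to the two aldehydes in one operation, the epoxide and the silyl ether being inert to ozone.

Step 9
Reactants: 13 dialdehyde
Product: 14 (2S,5R)-5-[(2S)-4-[(2S,3R)-3-[(3E)-4-iodobut-3-en-1-yl]-3-methyloxiran-2-yl]-2-(triethylsilyloxy)butan-2-yl]-2-methyloxolane-2-carbaldehyde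
Conditions: CrCl2, CHI3 (1.5 equiv), THF/dioxane, 0 °C
Reagents that add atoms: iodoform, IC(I)I
Why: Takai olefination with CHI3 and CrCl2 should convert the unhindered chain aldehyde into the (E)-iodoalkene, because the aldehyde on the quaternary ring carbon is neopentyl-like and reacts far more slowly with the bulky geminal dichromium reagent.

Step 10
Reactants: 14 iodoalkene aldehyde
Product: 15 (1E,4S,7R,8S,11S,12R)-4,7:11,12-diepoxy-4,8,12-trimethyl-8-(triethylsilyloxy)cyclotetradec-1-en-3-ol (cembrane ring numbering; both C3 epimers)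
Conditions: CrCl2, NiCl2 (cat.), DMSO/THF, rt, 2 mM
Reagents that add atoms: none
Why: Nozaki–Hiyama–Kishi reaction under high dilution (NiCl2-catalysed formation of the alkenylchromium species, which adds only to the aldehyde) should close the 14-membered ring with retention of the E geometry, the configuration of the new carbinol being irrelevant because it is oxidized next.

Step 11
Reactants: 15 macrocyclic allylic alcohol
Product: 16 (1E,4S,7R,8S,11S,12R)-4,7:11,12-diepoxy-4,8,12-trimethyl-8-(triethylsilyloxy)cyclotetradec-1-en-3-one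
Conditions: Dess–Martin periodinane, NaHCO3, CH2Cl2, rt
Reagents that add atoms: none
Why: Dess–Martin oxidation of the allylic alcohol under bicarbonate buffer gives the (E)-enone without touching epoxide or silyl ether.

Step 12
Reactants: 16 macrocyclic enone
Product: 17 dibenzyl 2-[(1S,4S,7R,8S,11S,12R)-4,7:11,12-diepoxy-4,8,12-trimethyl-3-oxo-8-(triethylsilyloxy)cyclotetradecyl]propanedioate
Conditions: dibenzyl malonate, LiAl(binaphthoxide)2 (10 mol %), KOt-Bu (9 mol %), 4 Å MS, THF, rt
Reagents that add atoms: dibenzyl malonate, O=C(CC(=O)OCc1ccccc1)OCc1ccccc1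
Why: Catalytic asymmetric Michael addition, in which the heterobimetallic binaphthoxide complex holds the enone and the malonate enolate together and exposes one face of the β-carbon, should set C1 as S under catalyst control (the ligand antipode is chosen for this face), the α′ position being quaternary so that no enolization competes.

Step 13
Reactants: 17 keto malonate
Product: 19 dibenzyl 2-[(1S,3R,4S,7R,8S,11S,12R)-3-acetoxy-4,7:11,12-diepoxy-4,8,12-trimethyl-8-(triethylsilyloxy)cyclotetradecyl]propanedioate, via secondary alcohol 18 (not isolated)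
Conditions: (S)-Me-CBS oxazaborolidine (0.3 equiv), BH3·SMe2, THF, −30 °C; MeOH quench; then Ac2O, pyridine, DMAP, CH2Cl2, 0 °C
Reagents that add atoms: acetic anhydride, CC(=O)OC(C)=O
Why: Corey–Bakshi–Shibata reduction, with the quaternary ring carbon as the large and the CH2 group as the small ketone substituent, should give the (3R)-alcohol with the (S)-catalyst, and acetylation in the same flask prevents six-membered lactonization onto a malonate ester.

Step 14
Reactants: 19 acetoxy dibenzyl malonate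
Product: 20 2-[(1S,3R,4S,7R,8S,11S,12R)-3-acetoxy-4,7:11,12-diepoxy-4,8,12-trimethyl-8-(triethylsilyloxy)cyclotetradecyl]propanedioic acid
Conditions: H2 (1 atm), 10% Pd/C, EtOAc, rt
Reagents that add atoms: none
Why: Hydrogenolysis of both benzyl esters over Pd/C frees the malonic acid under neutral conditions, there being no olefin left and the trisubstituted epoxide, acetate and silyl ether being stable to hydrogenation.

Step 15
Reactants: 20 epoxy malonic acid
Product: 22 3-acetoxy-8,11-dihydroxy α-carboxy ε-lactone (1S,3R,4S,7R,8S,11S,12S; lactone C16(=O)–O–C12; CO2H on C15; both C15 epimers), via silyl ether lactone 21 (not isolated)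
Conditions: CSA (0.2 equiv), CH2Cl2 (5 mM), 0 °C → rt; then MeOH, rt
Reagents that add atoms: none
Why: The acid activates the (11S,12R)-epoxide and one carboxyl group of the malonic acid on C1 attacks the tertiary carbon C12 from the face opposite the epoxide oxygen, so that the C12–O(epoxide) bond breaks as the new O–C12 bond forms; this is the classical epoxy acid to hydroxy lactone cyclization (carboxylic acid opening of an epoxide). The seven-membered lactone closes in the 7-exo-tet mode, the alternative attack at C11 being an 8-endo closure at the secondary carbon that stabilizes positive charge less well. C12 becomes S by inversion, so its configuration follows from the cis-epoxide made by asymmetric epoxidation, while C11 keeps its oxygen and its S configuration. The selectivity needed is that the carboxyl group alone opens the epoxide: the C8 hydroxyl, which could attack the same epoxide in a 5-exo or 6-endo manner, stays silylated until the epoxide is consumed and is freed only by the methanol added afterwards, and the C3 oxygen is already acetylated so that no six-membered lactone can form. Either carboxyl group gives the same constitution, and the epimer mixture at C15 is erased in the next step.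

Step 16
Reactants: 22 α-carboxy lactone diol
Product: 23 (1S,3R,4S,7R,8S,11S,12S)-3-acetoxy-4,7-epoxy-8,11-dihydroxycembr-15(17)-en-16,12-olide
Conditions: (CH2O)n, Et2NH, 1,4-dioxane, 70 °C
Reagents that add atoms: formaldehyde (from paraformaldehyde), C=O
Why: Decarboxylative Mannich methylenation (iminium ion from formaldehyde and diethylamine adds at the acidic α-carbon, then CO2 and the amine are lost) installs the exocyclic methylene and erases the undefined center at C15.

Step 17
Reactants: 23 11-hydroxy lactone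
Product: 24 CNP0343714.5, (1S,3R,4S,7R,8S,11S,12S)-3,11-diacetoxy-4,7-epoxy-8-hydroxycembr-15(17)-en-16,12-olide
Conditions: Ac2O, pyridine, DMAP (cat.), CH2Cl2, 0 °C → rt
Reagents that add atoms: acetic anhydride, CC(=O)OC(C)=O
Why: Acetylation with Ac2O and DMAP should be selective for the secondary C11 hydroxyl over the hindered tertiary C8 hydroxyl and gives the target.

Compound list
1 | (S)-(+)-linalool, (3S)-3,7-dimethylocta-1,6-dien-3-ol | C=C[C@@](C)(O)CCC=C(C)C | starting material
2 | (2E,6S)-2,6-dimethylocta-2,7-diene-1,6-diol | C=C[C@@](C)(O)CC/C=C(\C)CO | intermediate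
3 | (3S)-5-[(2S,3S)-3-(hydroxymethyl)-3-methyloxiran-2-yl]-3-methylpent-1-en-3-ol | C=C[C@@](C)(O)CC[C@@H]1O[C@@]1(C)CO | intermediate
4 | (2S)-2-[(2R,5S)-5-ethenyl-5-methyloxolan-2-yl]propane-1,2-diol | C=C[C@]1(C)CC[C@@H](O1)[C@@](C)(O)CO | intermediate
5 | 1-[(2R,5S)-5-ethenyl-5-methyloxolan-2-yl]ethan-1-one | C=C[C@]1(C)CC[C@@H](O1)C(C)=O | intermediate
6 | nerol, (2Z)-3,7-dimethylocta-2,6-dien-1-ol | OC/C=C(/C)CCC=C(C)C | starting material
7 | [(2S,3R)-3-methyl-3-(4-methylpent-3-en-1-yl)oxiran-2-yl]methanol | OC[C@@H]1O[C@]1(C)CCC=C(C)C | intermediate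
8 | [(2S,3R)-3-methyl-3-(4-methylpent-3-en-1-yl)oxiran-2-yl]methyl trifluoromethanesulfonate | O=S(=O)(OC[C@@H]1O[C@]1(C)CCC=C(C)C)C(F)(F)F | intermediate
9 | lithium enolate of 5 | C=C[C@]1(C)CC[C@@H](O1)C(=C)O[Li] | intermediate
10 | 1-[(2R,5S)-5-ethenyl-5-methyloxolan-2-yl]-3-[(2S,3R)-3-methyl-3-(4-methylpent-3-en-1-yl)oxiran-2-yl]propan-1-one | C=C[C@]1(C)CC[C@@H](O1)C(=O)CC[C@@H]1O[C@]1(C)CCC=C(C)C | intermediate
11 | bromomagnesium (2S)-2-[(2R,5S)-5-ethenyl-5-methyloxolan-2-yl]-4-[(2S,3R)-3-methyl-3-(4-methylpent-3-en-1-yl)oxiran-2-yl]butan-2-olate | C=C[C@]1(C)CC[C@@H](O1)[C@@](C)(O[Mg]Br)CC[C@@H]1O[C@]1(C)CCC=C(C)C | intermediate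
12 | triethylsilyl ether of the (2S)-tertiary alcohol from 11 | C=C[C@]1(C)CC[C@@H](O1)[C@@](C)(O[Si](CC)(CC)CC)CC[C@@H]1O[C@]1(C)CCC=C(C)C | intermediate
13 | (2S,5R)-2-methyl-5-[(2S)-4-[(2S,3R)-3-methyl-3-(3-oxopropyl)oxiran-2-yl]-2-(triethylsilyloxy)butan-2-yl]oxolane-2-carbaldehyde | O=C[C@]1(C)CC[C@@H](O1)[C@@](C)(O[Si](CC)(CC)CC)CC[C@@H]1O[C@]1(C)CCC=O | intermediate
14 | (2S,5R)-5-[(2S)-4-[(2S,3R)-3-[(3E)-4-iodobut-3-en-1-yl]-3-methyloxiran-2-yl]-2-(triethylsilyloxy)butan-2-yl]-2-methyloxolane-2-carbaldehyde | O=C[C@]1(C)CC[C@@H](O1)[C@@](C)(O[Si](CC)(CC)CC)CC[C@@H]1O[C@]1(C)CC/C=C/I | intermediate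
15 | (1E,4S,7R,8S,11S,12R)-4,7:11,12-diepoxy-4,8,12-trimethyl-8-(triethylsilyloxy)cyclotetradec-1-en-3-ol, C3 epimers | OC1/C=C/CC[C@@]2(C)O[C@H]2CC[C@](C)(O[Si](CC)(CC)CC)[C@H]2CC[C@]1(C)O2 | intermediate
16 | (1E,4S,7R,8S,11S,12R)-4,7:11,12-diepoxy-4,8,12-trimethyl-8-(triethylsilyloxy)cyclotetradec-1-en-3-one | O=C1/C=C/CC[C@@]2(C)O[C@H]2CC[C@](C)(O[Si](CC)(CC)CC)[C@H]2CC[C@]1(C)O2 | intermediate
17 | dibenzyl 2-[(1S,4S,7R,8S,11S,12R)-4,7:11,12-diepoxy-4,8,12-trimethyl-3-oxo-8-(triethylsilyloxy)cyclotetradecyl]propanedioate | O=C1C[C@@H](C(C(=O)OCc2ccccc2)C(=O)OCc2ccccc2)CC[C@@]2(C)O[C@H]2CC[C@](C)(O[Si](CC)(CC)CC)[C@H]2CC[C@]1(C)O2 | intermediate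
18 | dibenzyl 2-[(1S,3R,4S,7R,8S,11S,12R)-4,7:11,12-diepoxy-3-hydroxy-4,8,12-trimethyl-8-(triethylsilyloxy)cyclotetradecyl]propanedioate | O[C@@H]1C[C@@H](C(C(=O)OCc2ccccc2)C(=O)OCc2ccccc2)CC[C@@]2(C)O[C@H]2CC[C@](C)(O[Si](CC)(CC)CC)[C@H]2CC[C@]1(C)O2 | intermediate
19 | dibenzyl 2-[(1S,3R,4S,7R,8S,11S,12R)-3-acetoxy-4,7:11,12-diepoxy-4,8,12-trimethyl-8-(triethylsilyloxy)cyclotetradecyl]propanedioate | CC(=O)O[C@@H]1C[C@@H](C(C(=O)OCc2ccccc2)C(=O)OCc2ccccc2)CC[C@@]2(C)O[C@H]2CC[C@](C)(O[Si](CC)(CC)CC)[C@H]2CC[C@]1(C)O2 | intermediate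
20 | 2-[(1S,3R,4S,7R,8S,11S,12R)-3-acetoxy-4,7:11,12-diepoxy-4,8,12-trimethyl-8-(triethylsilyloxy)cyclotetradecyl]propanedioic acid | CC(=O)O[C@@H]1C[C@@H](C(C(=O)O)C(=O)O)CC[C@@]2(C)O[C@H]2CC[C@](C)(O[Si](CC)(CC)CC)[C@H]2CC[C@]1(C)O2 | intermediate
21 | α-carboxy ε-lactone with 3-OAc, 8-OSiEt3, 11-OH (1S,3R,4S,7R,8S,11S,12S; C15 epimers) | OC(=O)C1C(=O)O[C@@]2(C)CC[C@H]1C[C@@H](OC(C)=O)[C@]1(C)CC[C@@H](O1)[C@@](C)(O[Si](CC)(CC)CC)CC[C@@H]2O | intermediate
22 | α-carboxy ε-lactone with 3-OAc, 8-OH, 11-OH (1S,3R,4S,7R,8S,11S,12S; C15 epimers) | OC(=O)C1C(=O)O[C@@]2(C)CC[C@H]1C[C@@H](OC(C)=O)[C@]1(C)CC[C@@H](O1)[C@@](C)(O)CC[C@@H]2O | intermediate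
23 | (1S,3R,4S,7R,8S,11S,12S)-3-acetoxy-4,7-epoxy-8,11-dihydroxycembr-15(17)-en-16,12-olide | C=C1C(=O)O[C@@]2(C)CC[C@H]1C[C@@H](OC(C)=O)[C@]1(C)CC[C@@H](O1)[C@@](C)(O)CC[C@@H]2O | intermediate
24 | CNP0343714.5, (1S,3R,4S,7R,8S,11S,12S)-3,11-diacetoxy-4,7-epoxy-8-hydroxycembr-15(17)-en-16,12-olide | C=C1C(=O)O[C@@]2(C)CC[C@H]1C[C@@H](OC(C)=O)[C@]1(C)CC[C@@H](O1)[C@@](C)(O)CC[C@@H]2OC(C)=O | target

Total step count: 17. Longest linear sequence: 15 steps (steps 1–3 and 6–17, from (S)-linalool); steps 4–5 make the nerol-derived branch.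

Steps most likely to fail

Step 12. The malonate may add to the wrong face of the macrocyclic enone, or add too slowly next to the quaternary ring carbon (poor facial selectivity, low conversion). The fallback sets out from 16 and comes back at 23. Rhodium-catalysed asymmetric 1,4-addition of potassium isopropenyltrifluoroborate ([Rh(cod)Cl]2, BINAP antipode chosen for 1S) would give isopropenyl ketone F1. Oxazaborolidine reduction as in step 13 would give alcohol F2, and acetylation would give acetate F3. SeO2/t-BuOOH oxidation of the isopropenyl methyl group would give enal F4, and NaClO2 oxidation would give epoxy acrylic acid F5. CSA would then close the lactone by the same epoxide opening at C12 to give silyl ether lactone F6, and methanol would free 23.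

Step 6. O-alkylation of the enolate, proton transfer between enolate and product, or attack on the epoxide may erode the C-alkylation. The fallback sets out from 5 and comes back at 10. Condensation with N,N-dimethylhydrazine would give hydrazone F7. Its lithium azaenolate (LDA), which is softer and forms only at the methyl group, would be alkylated by triflate 8 to give alkylated hydrazone F8. Buffered Cu(OAc)2 hydrolysis would release ketone 10.

Step 10. Lewis-acidic chromium salts may open the epoxide, or the alkenylchromium species may be protonated before it reaches the hindered aldehyde (loss of the epoxide, reduction in place of ring closure). The fallback sets out from 13 and comes back at 15. Wittig methylenation of the unhindered aldehyde (Ph3P=CH2, one equivalent, −78 °C) would give olefin aldehyde F9. Vinylmagnesium bromide addition to the remaining aldehyde would give divinyl carbinol F10. Ring-closing metathesis with the second-generation Grubbs catalyst under high dilution would give macrocyclic allylic alcohol 15.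

Further compounds
F1 | step 12 | (1S,4S,7R,8S,11S,12R)-4,7:11,12-diepoxy-4,8,12-trimethyl-1-(prop-1-en-2-yl)-8-(triethylsilyloxy)cyclotetradecan-3-one | O=C1C[C@@H](C(C)=C)CC[C@@]2(C)O[C@H]2CC[C@](C)(O[Si](CC)(CC)CC)[C@H]2CC[C@]1(C)O2
F2 | step 12 | (3R)-alcohol from F1 | O[C@@H]1C[C@@H](C(C)=C)CC[C@@]2(C)O[C@H]2CC[C@](C)(O[Si](CC)(CC)CC)[C@H]2CC[C@]1(C)O2
F3 | step 12 | (3R)-acetate of F2 | CC(=O)O[C@@H]1C[C@@H](C(C)=C)CC[C@@]2(C)O[C@H]2CC[C@](C)(O[Si](CC)(CC)CC)[C@H]2CC[C@]1(C)O2
F4 | step 12 | 2-substituted acrolein from F3 (C16 aldehyde) | CC(=O)O[C@@H]1C[C@@H](C(=C)C=O)CC[C@@]2(C)O[C@H]2CC[C@](C)(O[Si](CC)(CC)CC)[C@H]2CC[C@]1(C)O2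
F5 | step 12 | epoxy acrylic acid from F4 | CC(=O)O[C@@H]1C[C@@H](C(=C)C(=O)O)CC[C@@]2(C)O[C@H]2CC[C@](C)(O[Si](CC)(CC)CC)[C@H]2CC[C@]1(C)O2
F6 | step 12 | 8-O-triethylsilyl ether of 23 | C=C1C(=O)O[C@@]2(C)CC[C@H]1C[C@@H](OC(C)=O)[C@]1(C)CC[C@@H](O1)[C@@](C)(O[Si](CC)(CC)CC)CC[C@@H]2O
F7 | step 6 | N,N-dimethylhydrazone of 5 | C=C[C@]1(C)CC[C@@H](O1)C(C)=NN(C)C
F8 | step 6 | N,N-dimethylhydrazone of 10 | C=C[C@]1(C)CC[C@@H](O1)C(=NN(C)C)CC[C@@H]1O[C@]1(C)CCC=C(C)C
F9 | step 10 | (2S,5R)-5-[(2S)-4-[(2S,3R)-3-(but-3-en-1-yl)-3-methyloxiran-2-yl]-2-(triethylsilyloxy)butan-2-yl]-2-methyloxolane-2-carbaldehyde | O=C[C@]1(C)CC[C@@H](O1)[C@@](C)(O[Si](CC)(CC)CC)CC[C@@H]1O[C@]1(C)CCC=C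
F10 | step 10 | 1-[(2S,5R)-5-[(2S)-4-[(2S,3R)-3-(but-3-en-1-yl)-3-methyloxiran-2-yl]-2-(triethylsilyloxy)butan-2-yl]-2-methyloxolan-2-yl]prop-2-en-1-ol, carbinol epimers | C=CC(O)[C@]1(C)CC[C@@H](O1)[C@@](C)(O[Si](CC)(CC)CC)CC[C@@H]1O[C@]1(C)CCC=C
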